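**Retrosynthetic overview**
1. Ring B (furan: O1, C2 carrying quinone ring A, C3, C4 carrying the acyloxy side chain, C5) is traced back to its 2,5-dihydro form on a hydroquinone; DDQ restores both oxidation levels in the last step.
2. Feature used: furan O1–C5–C4(=C3)–C2 is the unit HO–CH2–C(=CH)–CH2 of a 2-(hydroxymethyl)but-2-enyl chain on ring A, with the hydroxymethyl cis to the quinonylmethyl carbon. The O1–C2 bond is therefore cut; it forms from the quinone through its ortho-quinone methide tautomer by a 5-exo oxa-addition.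
3. The quinone comes from a 1,4-dimethoxyarene with (NH4)2Ce(NO3)6; the isovalerate sits on a 4R allylic alcohol made by CBS reduction of an enone.
4. The enone is joined at C3–C4 from an (E)-2-iodoalkenyl silyl ether (benzylated propargyl alcohol, syn-hydrostannation, iodination) and the Weinreb amide of 4-methylpent-3-enoic acid.
5. Ring order: ring A is bought; ring B is the only ring made, closed in step 11 and aromatised in step 12.

Key step: step 11

Remark: locants C1 to C8 refer to the octa-2,6-diene chain of the acyclic intermediates (C1 = arylmethyl carbon, C4 = carbinol carbon).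
Assumption: the minor hydrostannation regioisomer of step 3 (tin distal to the hydroxyl) is removed by chromatography of 7, and 20 is used as its mixture of ring epimers.

**Route**

Step 1
Reactants: 1 2,5-dimethoxybenzyl alcohol
Product: 2 2,5-dimethoxybenzyl bromide
Conditions: PBr3 (0.4 equiv), Et2O, 0 °C
Reagents that add atoms: phosphorus tribromide, BrP(Br)Br
Why: Bromination of an activated benzylic alcohol by SN2 displacement of its phosphite ester, which should leave the dimethoxyarene untouched at 0 °C.

Step 2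
Reactants: 3 propargyl alcohol; 2 2,5-dimethoxybenzyl bromide
Product: 5 4-(2,5-dimethoxyphenyl)but-2-yn-1-ol, via propargyl alcohol bis(bromomagnesium) derivative 4 (not isolated)
Conditions: EtMgBr (2.1 equiv), THF, 0 °C to rt; then CuCl (0.1 equiv), 2, THF, 60 °C; aq. NH4Cl
Reagents that add atoms: ethylmagnesium bromide, CC[Mg]Br (magnesium and bromine in intermediate 4 only)
Why: Copper-catalysed alkylation of an alkynyl Grignard reagent by a benzylic bromide, in which the magnesium alkoxide is too poor a nucleophile to compete with the acetylide carbon.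

Step 3
Reactants: 5 4-(2,5-dimethoxyphenyl)but-2-yn-1-ol
Product: 7 (E)-4-(2,5-dimethoxyphenyl)-2-iodobut-2-en-1-ol, via alkenylstannane 6 (not isolated)
Conditions: Bu3SnH (1.2 equiv), PdCl2(PPh3)2 (2 mol %), THF, 0 °C to rt; then I2 (1.3 equiv), CH2Cl2, 0 °C; aq. Na2S2O3
Reagents that add atoms: tributyltin hydride, CCCC[SnH](CCCC)CCCC (tin in intermediate 6 only); iodine, II
Why: Palladium-catalysed hydrostannation of a 2-alkyn-1-ol is a syn addition that puts tin on the carbon next to the carbinol, and iododestannylation keeps the alkene geometry, so the CH2OH group should end up cis to the arylmethyl group.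

Step 4
Reactants: 7 (E)-4-(2,5-dimethoxyphenyl)-2-iodobut-2-en-1-ol
Product: 8 (E)-tert-butyl{[4-(2,5-dimethoxyphenyl)-2-iodobut-2-enyl]oxy}dimethylsilane
Conditions: TBSCl (1.2 equiv), imidazole (2 equiv), CH2Cl2, 0 °C to rt
Reagents that add atoms: tert-butyldimethylsilyl chloride, CC(C)(C)[Si](C)(C)Cl
Why: Standard silylation of a primary allylic alcohol, which masks the hydroxyl for the organolithium step.

Step 5
Reactants: 9 4-methylpent-3-enoic acid
Product: 11 N-methoxy-N,4-dimethylpent-3-enamide, via acyl imidazolide 10 (not isolated)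
Conditions: 1,1'-carbonyldiimidazole (1.1 equiv), CH2Cl2, 0 °C to rt; then MeNHOMe·HCl (1.2 equiv), rt
Reagents that add atoms: 1,1'-carbonyldiimidazole, O=C(n1ccnc1)n1ccnc1 (imidazolyl group in intermediate 10 only); N,O-dimethylhydroxylamine hydrochloride, CNOC.Cl
Why: Weinreb amide formation through the acyl imidazolide, under conditions mild enough that the β,γ-alkene should not move into conjugation.

Step 6
Reactants: 8 (E)-tert-butyl{[4-(2,5-dimethoxyphenyl)-2-iodobut-2-enyl]oxy}dimethylsilane; 11 N-methoxy-N,4-dimethylpent-3-enamide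
Product: 13 (E)-3-[(tert-butyldimethylsilyloxy)methyl]-1-(2,5-dimethoxyphenyl)-7-methylocta-2,6-dien-4-one, via alkenyllithium 12 (not isolated)
Conditions: t-BuLi (2.05 equiv), Et2O, −78 °C; then 11 (1.2 equiv), −78 °C; sat. aq. NH4Cl at −78 °C
Reagents that add atoms: tert-butyllithium, [Li]C(C)(C)C (lithium in intermediate 12 only)
Why: Iodine–lithium exchange keeps the alkene geometry and the Weinreb ketone synthesis stops at the ketone, while the cold ether medium and the cold quench should suppress O-to-C silyl shift and alkene migration.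

Step 7
Reactants: 13 (E)-3-[(tert-butyldimethylsilyloxy)methyl]-1-(2,5-dimethoxyphenyl)-7-methylocta-2,6-dien-4-one
Product: 14 (2E,4R)-3-[(tert-butyldimethylsilyloxy)methyl]-1-(2,5-dimethoxyphenyl)-7-methylocta-2,6-dien-4-ol
Conditions: (S)-2-methyl-CBS-oxazaborolidine (0.3 equiv), catecholborane (1.8 equiv), toluene, −78 °C; MeOH
Reagents that add atoms: none
Why: CBS reduction in which the α-branched alkenyl group is the large and the CH2 group the small ketone substituent, so the (S)-catalyst should deliver hydride to the face that gives the 4R alcohol (the sense known for acetophenone giving (R)-1-phenylethanol), and catecholborane at −78 °C should spare the alkenes.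

Step 8
Reactants: 14 (2E,4R)-3-[(tert-butyldimethylsilyloxy)methyl]-1-(2,5-dimethoxyphenyl)-7-methylocta-2,6-dien-4-ol; 15 3-methylbutanoyl chloride
Product: 16 (2E,4R)-3-[(tert-butyldimethylsilyloxy)methyl]-1-(2,5-dimethoxyphenyl)-7-methylocta-2,6-dien-4-yl 3-methylbutanoate
Conditions: 15 (1.5 equiv), pyridine (3 equiv), 4-(dimethylamino)pyridine (0.1 equiv), CH2Cl2, 0 °C to rt
Reagents that add atoms: none
Why: Nucleophile-catalysed O-acylation that breaks only the O–H bond, so the C4 configuration is retained.

Step 9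
Reactants: 16 (2E,4R)-3-[(tert-butyldimethylsilyloxy)methyl]-1-(2,5-dimethoxyphenyl)-7-methylocta-2,6-dien-4-yl 3-methylbutanoate
Product: 17 (2E,4R)-1-(2,5-dimethoxyphenyl)-3-(hydroxymethyl)-7-methylocta-2,6-dien-4-yl 3-methylbutanoate
Conditions: HF·pyridine, pyridine, THF, 0 °C to rt
Reagents that add atoms: none
Why: Fluoride desilylation in a weakly acidic buffered medium, which should avoid acyl migration from the secondary ester to the freed primary hydroxyl.

Step 10
Reactants: 17 (2E,4R)-1-(2,5-dimethoxyphenyl)-3-(hydroxymethyl)-7-methylocta-2,6-dien-4-yl 3-methylbutanoate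
Product: 18 (2E,4R)-1-(3,6-dioxocyclohexa-1,4-dienyl)-3-(hydroxymethyl)-7-methylocta-2,6-dien-4-yl 3-methylbutanoate
Conditions: (NH4)2Ce(NO3)6 (2.5 equiv), MeCN/H2O (2:1), 0 °C, 15 min
Reagents that add atoms: water, O
Why: Oxidative demethylation of a 1,4-dimethoxyarene to the 1,4-benzoquinone, a fast reaction at 0 °C that is expected to tolerate the trisubstituted alkenes, the ester and the free alcohol; the quinone oxygens come from water and two molecules of methanol are lost.

Step 11
Reactants: 18 (2E,4R)-1-(3,6-dioxocyclohexa-1,4-dienyl)-3-(hydroxymethyl)-7-methylocta-2,6-dien-4-yl 3-methylbutanoate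
Product: 20 (1R)-1-[5-(2,5-dihydroxyphenyl)-2,5-dihydrofuran-3-yl]-4-methylpent-3-enyl 3-methylbutanoate (both epimers at the arylated ring carbon), via ortho-quinone methide 19 (not isolated)
Conditions: Et3N (0.3 equiv), degassed CH2Cl2 (0.01 M), 0 °C to rt, argon, dark
Reagents that add atoms: none
Why: Proposed new method: Et3N removes a proton from the C1 methylene, which is allylic and vinylogously alpha to a quinone carbonyl, and protonation on oxygen gives the hydroxy ortho-quinone methide 19, whose methide carbon is then attacked by the cis-held primary hydroxyl in an oxa-conjugate (1,4) addition that re-aromatises ring A as the hydroquinone. The closest known reaction type is the amine-induced tautomerisation of prenylated benzoquinones to ortho-quinone methides that close to 2H-chromen-6-ols, together with the capture of ortho-quinone methides by tethered alcohols; capture of such a tautomer by a side-chain hydroxyl to give a 2,5-dihydrofuran has not been shown. Ring B closes in the 5-exo-trig mode, the exocyclic methide double bond being the acceptor and the C2=C3 alkene of the chain already lying in the ring. The new stereocentre at the arylated ring carbon is not controlled by the remote C4 acyloxy centre, so both epimers are expected, which does not matter because this carbon becomes sp2 in step 12. The step needs hydroxyl capture to outrun oxa-6π closure of 19 to a chromenol and amine-induced acyl shift: the alkene geometry fixed in step 3 holds the hydroxyl within bonding distance of the methide carbon, the methide isomer with its side chain turned away from the carbonyl can only be captured by the hydroxyl, the electrocyclisation would have to build a fully substituted carbon beside the acyloxy-bearing branch, and a substoichiometric amine at low temperature under argon should keep acyl shift and redox exchange slow.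

Step 12
Reactants: 20 (1R)-1-[5-(2,5-dihydroxyphenyl)-2,5-dihydrofuran-3-yl]-4-methylpent-3-enyl 3-methylbutanoate
Product: 22 (1R)-1-[5-(3,6-dioxocyclohexa-1,4-dienyl)furan-3-yl]-4-methylpent-3-enyl 3-methylbutanoate, via dihydrofuranyl benzoquinone 21 (not isolated)
Conditions: DDQ (2.2 equiv), 1,4-dioxane, rt
Reagents that add atoms: none
Why: DDQ first oxidises the hydroquinone to benzoquinone 21 and a second equivalent dehydrogenates the 2,5-dihydrofuran (hydride abstraction from a ring C–H next to oxygen, then proton loss) to the aromatic furan, without touching the side-chain stereocentre.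

**Compound list**
1 | 2,5-dimethoxybenzyl alcohol | COc1ccc(OC)c(CO)c1 | starting material
2 | 2,5-dimethoxybenzyl bromide | COc1ccc(OC)c(CBr)c1 | intermediate
3 | propargyl alcohol | C#CCO | starting material
4 | bromomagnesium 3-(bromomagnesiooxy)prop-1-yn-1-ide (propargyl alcohol bis(bromomagnesium) derivative) | Br[Mg]C#CCO[Mg]Br | intermediate (not isolated)
5 | 4-(2,5-dimethoxyphenyl)but-2-yn-1-ol | COc1ccc(OC)c(CC#CCO)c1 | intermediate
6 | (E)-4-(2,5-dimethoxyphenyl)-2-(tributylstannyl)but-2-en-1-ol | CCCC[Sn](CCCC)(CCCC)/C(CO)=C/Cc1cc(OC)ccc1OC | intermediate (not isolated)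
7 | (E)-4-(2,5-dimethoxyphenyl)-2-iodobut-2-en-1-ol | I/C(CO)=C/Cc1cc(OC)ccc1OC | intermediate
8 | (E)-tert-butyl{[4-(2,5-dimethoxyphenyl)-2-iodobut-2-enyl]oxy}dimethylsilane | I/C(CO[Si](C)(C)C(C)(C)C)=C/Cc1cc(OC)ccc1OC | intermediate
9 | 4-methylpent-3-enoic acid | CC(C)=CCC(=O)O | starting material
10 | 1-(4-methylpent-3-enoyl)imidazole | CC(C)=CCC(=O)n1ccnc1 | intermediate (not isolated)
11 | N-methoxy-N,4-dimethylpent-3-enamide | CC(C)=CCC(=O)N(C)OC | intermediate
12 | alkenyllithium from 8 (lithium in place of iodine, geometry retained) | [Li]/C(CO[Si](C)(C)C(C)(C)C)=C/Cc1cc(OC)ccc1OC | intermediate (not isolated)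
13 | (E)-3-[(tert-butyldimethylsilyloxy)methyl]-1-(2,5-dimethoxyphenyl)-7-methylocta-2,6-dien-4-one | CC(C)=CCC(=O)/C(CO[Si](C)(C)C(C)(C)C)=C/Cc1cc(OC)ccc1OC | intermediate
14 | (2E,4R)-3-[(tert-butyldimethylsilyloxy)methyl]-1-(2,5-dimethoxyphenyl)-7-methylocta-2,6-dien-4-ol | CC(C)=CC[C@@H](O)/C(CO[Si](C)(C)C(C)(C)C)=C/Cc1cc(OC)ccc1OC | intermediate
15 | 3-methylbutanoyl chloride | CC(C)CC(Cl)=O | starting material
16 | (2E,4R)-3-[(tert-butyldimethylsilyloxy)methyl]-1-(2,5-dimethoxyphenyl)-7-methylocta-2,6-dien-4-yl 3-methylbutanoate | CC(C)=CC[C@@H](OC(=O)CC(C)C)/C(CO[Si](C)(C)C(C)(C)C)=C/Cc1cc(OC)ccc1OC | intermediate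
17 | (2E,4R)-1-(2,5-dimethoxyphenyl)-3-(hydroxymethyl)-7-methylocta-2,6-dien-4-yl 3-methylbutanoate | CC(C)=CC[C@@H](OC(=O)CC(C)C)/C(CO)=C/Cc1cc(OC)ccc1OC | intermediate
18 | (2E,4R)-1-(3,6-dioxocyclohexa-1,4-dienyl)-3-(hydroxymethyl)-7-methylocta-2,6-dien-4-yl 3-methylbutanoate | CC(C)=CC[C@@H](OC(=O)CC(C)C)/C(CO)=C/CC1=CC(=O)C=CC1=O | intermediate
19 | (2E,4R)-1-(3-hydroxy-6-oxocyclohexa-2,4-dienylidene)-3-(hydroxymethyl)-7-methylocta-2,6-dien-4-yl 3-methylbutanoate (ortho-quinone methide tautomer of 18, methide geometry not fixed) | CC(C)=CC[C@@H](OC(=O)CC(C)C)/C(CO)=C/C=C1C=C(O)C=CC1=O | intermediate (not isolated)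
20 | (1R)-1-[5-(2,5-dihydroxyphenyl)-2,5-dihydrofuran-3-yl]-4-methylpent-3-enyl 3-methylbutanoate (both epimers at the arylated ring carbon) | CC(C)=CC[C@@H](OC(=O)CC(C)C)C1=CC(OC1)c1cc(O)ccc1O | intermediate
21 | (1R)-1-[5-(3,6-dioxocyclohexa-1,4-dienyl)-2,5-dihydrofuran-3-yl]-4-methylpent-3-enyl 3-methylbutanoate (both ring epimers) | CC(C)=CC[C@@H](OC(=O)CC(C)C)C1=CC(OC1)C1=CC(=O)C=CC1=O | intermediate (not isolated)
22 | (1R)-1-[5-(3,6-dioxocyclohexa-1,4-dienyl)furan-3-yl]-4-methylpent-3-enyl 3-methylbutanoate | CC(C)=CC[C@@H](OC(=O)CC(C)C)c1coc(C2=CC(=O)C=CC2=O)c1 | target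

**Step count**
Total: 12 steps. Longest linear sequence: 11 steps (1 to 22 through steps 1 to 4 and 6 to 12); step 5 is a one-step branch.

**Steps most likely to fail**

Step 11 (proposed new method). The ortho-quinone methide may be diverted into oxa-6π ring closure (chromenol formation) before the hydroxyl captures it. The hydroquinone product and unreacted quinone may also exchange redox state, and the amine may induce acyl shift from the secondary to the primary oxygen. The fallback uses only known chemistry: the furan is bought ready-made and the aryl–furan bond is made by Suzuki coupling. It leaves the main line at Weinreb amide 11 (and uses 15) and rejoins it at target 22. 3-Furyllithium (3-bromofuran, n-BuLi, THF, −78 °C) is acylated by 11 to give 1-(furan-3-yl)-4-methylpent-3-en-1-one F1. CBS reduction under the conditions of step 7 should give (1R)-1-(furan-3-yl)-4-methylpent-3-en-1-ol F2, and acylation with 15 as in step 8 gives (1R)-1-(furan-3-yl)-4-methylpent-3-enyl 3-methylbutanoate F3. Sterically governed C–H borylation ([Ir(OMe)(cod)]2, 4,4'-di-tert-butyl-2,2'-bipyridine, B2pin2, hexane, rt) should take place at the furan carbon next to oxygen and remote from the side chain, giving (1R)-4-methyl-1-[5-(4,4,5,5-tetramethyl-1,3,2-dioxaborolan-2-yl)furan-3-yl]pent-3-enyl 3-methylbutanoate F4. Commercial 2-bromohydroquinone is silylated (TBSCl, imidazole) to 2-bromo-1,4-bis(tert-butyldimethylsilyloxy)benzene F5. Suzuki coupling of F4 with F5 (Pd(dppf)Cl2, K3PO4, dioxane/H2O, 60 °C) gives (1R)-1-{5-[2,5-bis(tert-butyldimethylsilyloxy)phenyl]furan-3-yl}-4-methylpent-3-enyl 3-methylbutanoate F6. Bu4NF buffered with AcOH (THF, 0 °C) frees (1R)-1-[5-(2,5-dihydroxyphenyl)furan-3-yl]-4-methylpent-3-enyl 3-methylbutanoate F7, and Ag2O (Et2O, MgSO4, rt) oxidises F7 to 22.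

Step 12. Dehydrogenation of the dihydrofuran may stall once ring A has become an electron-poor quinone, and the electron-rich furan of the product may be degraded by excess DDQ. The fallback separates the two oxidations by masking the hydroquinone; it sets out from 20 and returns at 22. Silylation of 20 (TBSCl, imidazole, DMF) gives (1R)-1-{5-[2,5-bis(tert-butyldimethylsilyloxy)phenyl]-2,5-dihydrofuran-3-yl}-4-methylpent-3-enyl 3-methylbutanoate F8. Dehydrogenation of the dihydrofuran beside an electron-rich arene (DDQ, 1.1 equiv, benzene, rt, or MnO2, CH2Cl2) gives the furan (1R)-1-{5-[2,5-bis(tert-butyldimethylsilyloxy)phenyl]furan-3-yl}-4-methylpent-3-enyl 3-methylbutanoate F6. Buffered Bu4NF then gives the furyl hydroquinone (1R)-1-[5-(2,5-dihydroxyphenyl)furan-3-yl]-4-methylpent-3-enyl 3-methylbutanoate F7, and Ag2O converts F7 into 22.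

Step 6. The alkenyllithium may deprotonate the amide at its allylic alpha-CH2 instead of adding, the β,γ-alkene of the ketone may migrate into conjugation, and the silyl group may shift from oxygen to carbon in the alkenyllithium. The fallback sets the stereocentre by reagent-controlled allylation instead of ketone reduction and avoids any β,γ-unsaturated carbonyl compound; it sets out from 8 and returns at 14. Alkenyllithium 12, made from 8 as in step 6, is quenched with DMF to give the enal (E)-2-[(tert-butyldimethylsilyloxy)methyl]-4-(2,5-dimethoxyphenyl)but-2-enal F9. Brown allylation with the Ipc2B(allyl) reagent made from (+)-Ipc2BOMe (the (−)-α-pinene series) and allylmagnesium bromide (Et2O, −78 °C; then NaOH, H2O2) should give (2E,4R)-3-[(tert-butyldimethylsilyloxy)methyl]-1-(2,5-dimethoxyphenyl)hepta-2,6-dien-4-ol F10. Cross-metathesis of F10 with 2-methyl-2-butene (second-generation Grubbs catalyst RuCl2(=CHPh)(H2IMes)(PCy3), 40 °C) turns the terminal alkene into the prenyl terminus and delivers 14.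

**Further compounds**
F1 | step 11 | 1-(furan-3-yl)-4-methylpent-3-en-1-one | CC(C)=CCC(=O)c1ccoc1
F2 | step 11 | (1R)-1-(furan-3-yl)-4-methylpent-3-en-1-ol | CC(C)=CC[C@@H](O)c1ccoc1
F3 | step 11 | (1R)-1-(furan-3-yl)-4-methylpent-3-enyl 3-methylbutanoate | CC(C)=CC[C@@H](OC(=O)CC(C)C)c1ccoc1
F4 | step 11 | (1R)-4-methyl-1-[5-(4,4,5,5-tetramethyl-1,3,2-dioxaborolan-2-yl)furan-3-yl]pent-3-enyl 3-methylbutanoate | CC(C)=CC[C@@H](OC(=O)CC(C)C)c1coc(B2OC(C)(C)C(C)(C)O2)c1
F5 | step 11 | 2-bromo-1,4-bis(tert-butyldimethylsilyloxy)benzene | Brc1cc(O[Si](C)(C)C(C)(C)C)ccc1O[Si](C)(C)C(C)(C)C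
F6 | step 11 | (1R)-1-{5-[2,5-bis(tert-butyldimethylsilyloxy)phenyl]furan-3-yl}-4-methylpent-3-enyl 3-methylbutanoate | CC(C)=CC[C@@H](OC(=O)CC(C)C)c1coc(-c2cc(O[Si](C)(C)C(C)(C)C)ccc2O[Si](C)(C)C(C)(C)C)c1
F7 | step 11 | (1R)-1-[5-(2,5-dihydroxyphenyl)furan-3-yl]-4-methylpent-3-enyl 3-methylbutanoate | CC(C)=CC[C@@H](OC(=O)CC(C)C)c1coc(-c2cc(O)ccc2O)c1
F8 | step 12 | (1R)-1-{5-[2,5-bis(tert-butyldimethylsilyloxy)phenyl]-2,5-dihydrofuran-3-yl}-4-methylpent-3-enyl 3-methylbutanoate (both ring epimers) | CC(C)=CC[C@@H](OC(=O)CC(C)C)C1=CC(OC1)c1cc(O[Si](C)(C)C(C)(C)C)ccc1O[Si](C)(C)C(C)(C)C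
F9 | step 6 | (E)-2-[(tert-butyldimethylsilyloxy)methyl]-4-(2,5-dimethoxyphenyl)but-2-enal | O=C/C(CO[Si](C)(C)C(C)(C)C)=C/Cc1cc(OC)ccc1OC
F10 | step 6 | (2E,4R)-3-[(tert-butyldimethylsilyloxy)methyl]-1-(2,5-dimethoxyphenyl)hepta-2,6-dien-4-ol | C=CC[C@@H](O)/C(CO[Si](C)(C)C(C)(C)C)=C/Cc1cc(OC)ccc1OC
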